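**Retrosynthetic overview**

- Monochlorosulochrin is the bis-MOM ether of itself after acid treatment; no ring is formed anywhere in the route, both benzene rings are bought.
- The strategy rests on ring B: C1' carries the ketone carbonyl and sits between the phenolic oxygens on C2' and C6'. This ortho-hydroxyaryl ketone is the formal insertion of a C1'≡C2' aryne (alkoxy at C6') into the C–O bond of the ring A carboxylic acid, so C1'–C(=O) and C2'–O are cut together.
- The aryne precursor, an ortho-silylaryl triflate, comes from 2-chloro-3-methylphenol: MOM ether, sterically controlled C–H borylation/oxidation to place the second oxygen, carbamate-directed silylation between the two oxygens, carbamate to triflate.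
- The ring A acid, a phthalic half ester, comes from methyl 3,5-dihydroxybenzoate: formylation at C2, MOM on the free para-OH, methyl on the chelated ortho-OH, CHO to CO2H.
- Order: the two arenes are made separately, joined in the aryne step, then deprotected.

Key step: step 10

Remark on the chemistry: the target has no stereocentre and is achiral, so the single-enantiomer requirement is met without stereocontrol; regiochemistry is the only selectivity to secure. Both starting phenols are taken as commercial. Ring A numbering: C1 CO2Me, C2 acyl, C3 OMe, C5 OH. Ring B numbering: C1' acyl, C2' OH (next to C3'–H), C4' CH3, C5' Cl, C6' OH.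

**Route**

Step 1
Reactants: 1 2-chloro-3-methylphenol
Product: 2 2-chloro-1-(methoxymethoxy)-3-methylbenzene
Conditions: MOMCl, iPr2NEt, CH2Cl2, 0 °C → rt
Reagents that add atoms: chloromethyl methyl ether, COCCl
Why: Williamson-type O-alkylation of the phenol gives the MOM ether, and this oxygen, fixed next to chlorine from the start, becomes O–C6' of the target.

Step 2
Reactants: 2 2-chloro-1-(methoxymethoxy)-3-methylbenzene
Product: 4 4-chloro-3-(methoxymethoxy)-5-methylphenol, via aryl boronate 3 (not isolated)
Conditions: [Ir(OMe)(cod)]2 (cat.), dtbpy (cat.), B2pin2 (1.0 equiv), THF, 80 °C; then 30% H2O2, aq NaOH, THF, 0 °C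
Reagents that add atoms: hydrogen peroxide, OO
Why: Iridium-catalysed C–H borylation is sterically controlled and should take the only C–H of the 1,2,3-trisubstituted ring that has no ortho substituent (para to Cl), and oxidation of the C–B bond then puts the hydroxyl at that carbon.

Step 3
Reactants: 4 4-chloro-3-(methoxymethoxy)-5-methylphenol
Product: 5 4-chloro-3-(methoxymethoxy)-5-methylphenyl N-isopropylcarbamate
Conditions: i-PrNCO, Et3N (cat.), CH2Cl2, rt
Reagents that add atoms: isopropyl isocyanate, CC(C)N=C=O
Why: Base-catalysed addition of the phenol to the isocyanate gives the secondary carbamate that serves both as directing group and as a later-cleavable phenol mask.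

Step 4
Reactants: 5 4-chloro-3-(methoxymethoxy)-5-methylphenyl N-isopropylcarbamate
Product: 9 4-chloro-3-(methoxymethoxy)-5-methyl-2-(trimethylsilyl)phenyl N-isopropylcarbamate, via N-silyl carbamate 6 (not isolated), via aryllithium 7 (not isolated), via N-silyl aryl silane 8 (not isolated)
Conditions: TBSOTf (1.1 equiv), TMEDA, Et2O, 0 °C → rt; n-BuLi, TMEDA, −78 °C; TMSCl, −78 °C → rt; aq NaHSO4 work-up (brief, cold)
Reagents that add atoms: chlorotrimethylsilane, C[Si](C)(C)Cl
Why: Directed ortho-metalation with in situ N-silyl protection of the carbamate should lithiate C2, the one position flanked by both directing groups (carbamate and OMOM), at a temperature where the aryl chloride is inert, and TMSCl traps the anion before the labile N–Si bond is hydrolysed on work-up.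

Step 5
Reactants: 9 4-chloro-3-(methoxymethoxy)-5-methyl-2-(trimethylsilyl)phenyl N-isopropylcarbamate
Product: 11 4-chloro-3-(methoxymethoxy)-5-methyl-2-(trimethylsilyl)phenyl trifluoromethanesulfonate, via silyl phenol 10 (not isolated)
Conditions: DBU, Et2NH, MeCN, 40 °C; then PhNTf2, rt
Reagents that add atoms: N-phenylbis(trifluoromethanesulfonimide), O=S(=O)(N(c1ccccc1)S(=O)(=O)C(F)(F)F)C(F)(F)F
Why: The N–H carbamate is cleaved by an E1cB elimination (the isocyanate is trapped by diethylamine) and the amidinium phenoxide is sulfonylated in the same flask by the mild triflyl donor, without touching the MOM ether or the C–Si bond.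

Step 6
Reactants: 12 methyl 3,5-dihydroxybenzoate
Product: 14 methyl 2-formyl-3,5-dihydroxybenzoate, via iminium salt 13 (not isolated)
Conditions: POCl3, DMF, MeCN, 0 °C → rt; then H2O, 50 °C
Reagents that add atoms: N,N-dimethylformamide, CN(C)C=O; water, O
Why: Vilsmeier–Haack formylation of the resorcinol-type ring should take place at C2, ortho to one hydroxyl and para to the other, as it does in 5-substituted resorcinols, and not at C4 between the two hydroxyls; hydrolysis of the iminium salt gives the aldehyde.

Step 7
Reactants: 14 methyl 2-formyl-3,5-dihydroxybenzoate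
Product: 15 methyl 2-formyl-3-hydroxy-5-(methoxymethoxy)benzoate
Conditions: MOMCl (1.05 equiv), iPr2NEt, CH2Cl2, 0 °C
Reagents that add atoms: chloromethyl methyl ether, COCCl
Why: Selective O-alkylation of a 2,4-dihydroxybenzaldehyde pattern: the hydroxyl para to the formyl group is the more acidic and is free, whereas the ortho hydroxyl is held in a hydrogen bond to the aldehyde and stays untouched.

Step 8
Reactants: 15 methyl 2-formyl-3-hydroxy-5-(methoxymethoxy)benzoate
Product: 16 methyl 2-formyl-3-methoxy-5-(methoxymethoxy)benzoate
Conditions: MeI, K2CO3, DMF, rt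
Reagents that add atoms: iodomethane, CI
Why: Williamson methylation of the remaining chelated phenol in a polar aprotic solvent, with the ester, the aldehyde and the MOM ether stable to carbonate.

Step 9
Reactants: 16 methyl 2-formyl-3-methoxy-5-(methoxymethoxy)benzoate
Product: 17 2-methoxy-6-(methoxycarbonyl)-4-(methoxymethoxy)benzoic acid
Conditions: NaClO2, NaH2PO4, 2-methyl-2-butene, t-BuOH/H2O, rt
Reagents that add atoms: sodium chlorite, [Na+].[O-]Cl=O
Why: Pinnick oxidation converts the hindered aldehyde into the acid at buffered pH, where the MOM ether and the methyl ester survive, and the alkene scavenger keeps hypochlorous acid away from the electron-rich ring.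

Step 10
Reactants: 11 4-chloro-3-(methoxymethoxy)-5-methyl-2-(trimethylsilyl)phenyl trifluoromethanesulfonate; 17 2-methoxy-6-(methoxycarbonyl)-4-(methoxymethoxy)benzoic acid
Product: 19 methyl 2-[3-chloro-6-hydroxy-2-(methoxymethoxy)-4-methylbenzoyl]-3-methoxy-5-(methoxymethoxy)benzoate, via aryne 18 (not isolated)
Conditions: 11 (1.5 equiv), CsF (4 equiv), anhydrous THF, 125 °C, sealed tube
Reagents that add atoms: none
Why: Fluoride attacks silicon of 11 and the resulting aryl anion expels triflate to give the 3-alkoxyaryne 18, to which the carboxylate oxygen of 17 adds at the aryne carbon remote from OMOM, because the inductively withdrawing OMOM group polarises the aryne and stabilises the negative charge that develops on the carbon next to it. This aryl anion lies ortho to the new ester oxygen and attacks the ester carbonyl through a four-membered transition state (an anionic Fries-type 1,3-O→C acyl shift), and the adduct opens to the diaryl ketone and the C2' phenoxide, so that C2'–O and C1'–C(=O) are formed in one operation. The closest known reaction type is the fluoride-induced insertion of arynes into the C–O bond of carboxylic acids to give ortho-hydroxyaryl ketones, in which 3-alkoxyarynes deliver the 2-hydroxy-6-alkoxyaryl ketone. No ring is closed and no stereocentre is made. The step needs regioselective addition, which the OMOM group on the aryne secures while the remote Cl and CH3 groups leave the polarisation unchanged, and it needs acyl transfer to outrun protonation of the aryl anion and attack on the neighbouring CO2Me, which anhydrous aprotic conditions at high temperature and the acyl carbon held directly beside the carbanion should secure.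

Step 11
Reactants: 19 methyl 2-[3-chloro-6-hydroxy-2-(methoxymethoxy)-4-methylbenzoyl]-3-methoxy-5-(methoxymethoxy)benzoate
Product: 20 monochlorosulochrin, methyl 2-(3-chloro-2,6-dihydroxy-4-methylbenzoyl)-5-hydroxy-3-methoxybenzoate
Conditions: HCl (3 M), MeOH, 45 °C
Reagents that add atoms: none
Why: Acid-catalysed acetal cleavage removes both MOM groups by transfer of the formaldehyde unit to methanol, while the aryl methyl ether is stable and the methyl ester is degenerate towards transesterification in methanol.

**Compound list**

1 | 2-chloro-3-methylphenol | Cc1cccc(O)c1Cl | starting material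
2 | 2-chloro-1-(methoxymethoxy)-3-methylbenzene | COCOc1cccc(C)c1Cl | intermediate
3 | 2-[4-chloro-3-(methoxymethoxy)-5-methylphenyl]-4,4,5,5-tetramethyl-1,3,2-dioxaborolane | COCOc1cc(B2OC(C)(C)C(C)(C)O2)cc(C)c1Cl | intermediate (not isolated)
4 | 4-chloro-3-(methoxymethoxy)-5-methylphenol | COCOc1cc(O)cc(C)c1Cl | intermediate
5 | 4-chloro-3-(methoxymethoxy)-5-methylphenyl N-isopropylcarbamate | COCOc1cc(OC(=O)NC(C)C)cc(C)c1Cl | intermediate
6 | 4-chloro-3-(methoxymethoxy)-5-methylphenyl N-(tert-butyldimethylsilyl)-N-isopropylcarbamate | COCOc1cc(OC(=O)N(C(C)C)[Si](C)(C)C(C)(C)C)cc(C)c1Cl | intermediate (not isolated)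
7 | 4-chloro-2-lithio-3-(methoxymethoxy)-5-methylphenyl N-(tert-butyldimethylsilyl)-N-isopropylcarbamate | COCOc1c([Li])c(OC(=O)N(C(C)C)[Si](C)(C)C(C)(C)C)cc(C)c1Cl | intermediate (not isolated)
8 | 4-chloro-3-(methoxymethoxy)-5-methyl-2-(trimethylsilyl)phenyl N-(tert-butyldimethylsilyl)-N-isopropylcarbamate | COCOc1c([Si](C)(C)C)c(OC(=O)N(C(C)C)[Si](C)(C)C(C)(C)C)cc(C)c1Cl | intermediate (not isolated)
9 | 4-chloro-3-(methoxymethoxy)-5-methyl-2-(trimethylsilyl)phenyl N-isopropylcarbamate | COCOc1c([Si](C)(C)C)c(OC(=O)NC(C)C)cc(C)c1Cl | intermediate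
10 | 4-chloro-3-(methoxymethoxy)-5-methyl-2-(trimethylsilyl)phenol | COCOc1c([Si](C)(C)C)c(O)cc(C)c1Cl | intermediate (not isolated)
11 | 4-chloro-3-(methoxymethoxy)-5-methyl-2-(trimethylsilyl)phenyl trifluoromethanesulfonate | COCOc1c([Si](C)(C)C)c(OS(=O)(=O)C(F)(F)F)cc(C)c1Cl | intermediate
12 | methyl 3,5-dihydroxybenzoate | COC(=O)c1cc(O)cc(O)c1 | starting material
13 | N-[2,4-dihydroxy-6-(methoxycarbonyl)benzylidene]-N-methylmethanaminium chloride | COC(=O)c1cc(O)cc(O)c1C=[N+](C)C.[Cl-] | intermediate (not isolated)
14 | methyl 2-formyl-3,5-dihydroxybenzoate | COC(=O)c1cc(O)cc(O)c1C=O | intermediate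
15 | methyl 2-formyl-3-hydroxy-5-(methoxymethoxy)benzoate | COC(=O)c1cc(OCOC)cc(O)c1C=O | intermediate
16 | methyl 2-formyl-3-methoxy-5-(methoxymethoxy)benzoate | COC(=O)c1cc(OCOC)cc(OC)c1C=O | intermediate
17 | 2-methoxy-6-(methoxycarbonyl)-4-(methoxymethoxy)benzoic acid | COC(=O)c1cc(OCOC)cc(OC)c1C(=O)O | intermediate
18 | 4-chloro-3-(methoxymethoxy)-5-methylbenzyne (1,2-didehydro, triple bond between the former C–OTf and C–Si carbons) | COCOC1=C(Cl)C(C)=CC#C1 | intermediate (not isolated)
19 | methyl 2-[3-chloro-6-hydroxy-2-(methoxymethoxy)-4-methylbenzoyl]-3-methoxy-5-(methoxymethoxy)benzoate | COC(=O)c1cc(OCOC)cc(OC)c1C(=O)c1c(O)cc(C)c(Cl)c1OCOC | intermediate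
20 | monochlorosulochrin, methyl 2-(3-chloro-2,6-dihydroxy-4-methylbenzoyl)-5-hydroxy-3-methoxybenzoate | COC(=O)c1cc(O)cc(OC)c1C(=O)c1c(O)cc(C)c(Cl)c1O | target

**Step count**

Total step count: 11. Longest linear sequence: 7 steps (steps 1–5, 10 and 11); the ring A branch (steps 6–9) joins at step 10.

**Steps most likely to fail**

1. Step 10 (aryne insertion). The aryl anion formed after C–O addition may be protonated before it reaches the doubly ortho-substituted acyl carbon, so that the reaction stops at the aryl ester. The caesium phenoxide of the product may also add to a second aryne or close onto ring A with loss of methoxide, and some addition with the opposite regiochemistry may occur.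
   Fallback, setting out from 4 and 16 and returning to the route at 20: phenol 4 is protected with MOMCl/iPr2NEt to give 2-chloro-1,5-bis(methoxymethoxy)-3-methylbenzene F1. n-BuLi in THF at 0 °C should lithiate the carbon between the two MOM ethers to give 3-chloro-2,6-bis(methoxymethoxy)-4-methylphenyllithium F2, which is added to aldehyde 16 at −78 °C. The alkoxide closes on the neighbouring methyl ester to give the racemic 3-arylphthalide F3. Aqueous NaOH in MeOH opens the lactone to the sodium hydroxy-carboxylate F4, which is oxidised in the same alkaline solution with KMnO4 to the keto acid F5. MeI/K2CO3 in DMF gives the tris-MOM keto ester F6, and the conditions of step 11 remove all three MOM groups to give 20.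

2. Step 4 (directed silylation). The silyl triflate may cleave the aryl MOM ether, chlorine–lithium exchange may compete with deprotonation, and the carbamoyl group may migrate to carbon (anionic Fries shift) if the lithiated species warms before it is trapped.
   Fallback, setting out from 4 and returning at 11: phenol 4 is acylated with Et2NCOCl/K2CO3 in MeCN to give 4-chloro-3-(methoxymethoxy)-5-methylphenyl N,N-diethylcarbamate F7, which needs no silyl triflate. s-BuLi/TMEDA in THF at −78 °C gives the 2-lithio carbamate F8, which is trapped with TMSCl to give 4-chloro-3-(methoxymethoxy)-5-methyl-2-(trimethylsilyl)phenyl N,N-diethylcarbamate F9. Reductive cleavage of the tertiary carbamate with Cp2Zr(H)Cl in THF at rt gives the silyl phenol 10, isolated in this variant, and Tf2O/pyridine in CH2Cl2 at 0 °C gives 11.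

3. Step 6 (formylation of the free dihydroxy ester). The ester deactivates the ring and conversion may be poor, the phenols may be O-formylated instead, and some attack may occur at C4 between the two hydroxyl groups.
   Fallback, setting out from 12 and returning at 17, replacing steps 6–9: monomethylation of 12 with MeI (1 equiv)/K2CO3 in acetone gives methyl 3-hydroxy-5-methoxybenzoate F10 (also an article of commerce). Iodination with NIS and catalytic TsOH in MeCN at 0 °C, followed by chromatographic separation from the isomer iodinated ortho to the hydroxyl, gives methyl 5-hydroxy-2-iodo-3-methoxybenzoate F11 (iodine para to OH). MOMCl/iPr2NEt gives methyl 2-iodo-3-methoxy-5-(methoxymethoxy)benzoate F12. Iodine–magnesium exchange with iPrMgCl·LiCl in THF at −40 °C gives the arylmagnesium chloride F13, which is carboxylated with CO2 and acidified to give 17.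

Further compounds
F1 | step 10 | 2-chloro-1,5-bis(methoxymethoxy)-3-methylbenzene | COCOc1cc(OCOC)c(Cl)c(C)c1
F2 | step 10 | 3-chloro-2,6-bis(methoxymethoxy)-4-methylphenyllithium | COCOc1cc(C)c(Cl)c(OCOC)c1[Li]
F3 | step 10 | 3-[3-chloro-2,6-bis(methoxymethoxy)-4-methylphenyl]-4-methoxy-6-(methoxymethoxy)isobenzofuran-1(3H)-one (racemic) | COCOc1cc(OC)c2C(c3c(OCOC)cc(C)c(Cl)c3OCOC)OC(=O)c2c1
F4 | step 10 | sodium 2-{[3-chloro-2,6-bis(methoxymethoxy)-4-methylphenyl](hydroxy)methyl}-3-methoxy-5-(methoxymethoxy)benzoate (racemic) | COCOc1cc(OC)c(C(O)c2c(OCOC)cc(C)c(Cl)c2OCOC)c(C(=O)[O-])c1.[Na+]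
F5 | step 10 | 2-[3-chloro-2,6-bis(methoxymethoxy)-4-methylbenzoyl]-3-methoxy-5-(methoxymethoxy)benzoic acid | COCOc1cc(OC)c(C(=O)c2c(OCOC)cc(C)c(Cl)c2OCOC)c(C(=O)O)c1
F6 | step 10 | methyl 2-[3-chloro-2,6-bis(methoxymethoxy)-4-methylbenzoyl]-3-methoxy-5-(methoxymethoxy)benzoate | COCOc1cc(OC)c(C(=O)c2c(OCOC)cc(C)c(Cl)c2OCOC)c(C(=O)OC)c1
F7 | step 4 | 4-chloro-3-(methoxymethoxy)-5-methylphenyl N,N-diethylcarbamate | CCN(CC)C(=O)Oc1cc(C)c(Cl)c(OCOC)c1
F8 | step 4 | 4-chloro-2-lithio-3-(methoxymethoxy)-5-methylphenyl N,N-diethylcarbamate | CCN(CC)C(=O)Oc1cc(C)c(Cl)c(OCOC)c1[Li]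
F9 | step 4 | 4-chloro-3-(methoxymethoxy)-5-methyl-2-(trimethylsilyl)phenyl N,N-diethylcarbamate | CCN(CC)C(=O)Oc1cc(C)c(Cl)c(OCOC)c1[Si](C)(C)C
F10 | step 6 | methyl 3-hydroxy-5-methoxybenzoate | COC(=O)c1cc(O)cc(OC)c1
F11 | step 6 | methyl 5-hydroxy-2-iodo-3-methoxybenzoate | COC(=O)c1cc(O)cc(OC)c1I
F12 | step 6 | methyl 2-iodo-3-methoxy-5-(methoxymethoxy)benzoate | COC(=O)c1cc(OCOC)cc(OC)c1I
F13 | step 6 | [2-methoxy-6-(methoxycarbonyl)-4-(methoxymethoxy)phenyl]magnesium chloride | COC(=O)c1cc(OCOC)cc(OC)c1[Mg]Cl
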